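**Retrosynthetic overview**

1. Numbering: C1–C5 and C10 form the cyclohexenone (C10 ketone, C1=C2, C4 carbinol, C5 quaternary); C18 is the lactone carbonyl, C19 the lactone CH2, and C6–C7 the linker to pyrone C3.
2. Cyclohexenone (formed last): C1–C2 is cut back to the C10 methyl ketone and a C2 acetal on the C4 side chain (enol silane addition to the acetal, then loss of the alkoxy group).
3. γ-Lactone (the feature the plan rests on): the C4–C5 bond inside this ring joins C5, the α-carbon of the C10 ketone, to carbinol C4, which carries lactone carbonyl C18. It is therefore an aldol bond between a ketone enolate and an α-keto ester already linked through the C19–O–C18 ester; hydride addition to C6 of an acyclic C5=C6 enone makes that enolate, and the ring and both stereocenters form together.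
4. Enone keto ester: from a 2-(bromomethyl) enone and the potassium salt of dioxolane-masked 2,4-dioxobutanoic acid; the enone comes from a propargylic alcohol by hydroxyl-directed hydrostannation, iodination and coupling with an acetyl equivalent.
5. Pyrone (formed first): 6-endo lactonisation of a (Z)-enynoate built from tert-butyl acetoacetate, a four-carbon propargylic chloride and 3-ethynylfuran. Ring order: pyrone, γ-lactone, cyclohexenone.

Key step: step 14

**Remarks on the chemistry (assumptions)**

- C2 is carried as a 1,3-dioxolane rather than an acyclic acetal, because a ring-opened dioxolane re-closes after any β-elimination next to the keto ester, and the keto ester is then available from a commercial Grignard reagent.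
- The C5=C6 geometry of the key-step precursor is of no consequence, since C6 becomes a CH2 group; it is drawn as the isomer that the trans-hydrostannation delivers.
- Which antipode of the bisphosphine gives the (4R,5R) series cannot be derived with certainty; the sense of induction is to be established in a pilot run.
- The aldehyde is never liberated after the key step, because a free C2 aldehyde would make C3 acidic next to the C4 oxygen and invite β-elimination.

**Route**

Step 1
Reactants: 1 4-chlorobut-2-yn-1-ol
Product: 2 tert-butyl[(4-chlorobut-2-yn-1-yl)oxy]dimethylsilane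
Conditions: TBSCl, imidazole, CH2Cl2, 0 °C → rt
Reagents that add atoms: tert-butyldimethylsilyl chloride, CC(C)(C)[Si](C)(C)Cl
Why: Standard silylation of a primary alcohol, which protects the hydroxyl through the enol triflate step and leaves the propargylic chloride for alkylation.

Step 2
Reactants: 2 tert-butyl[(4-chlorobut-2-yn-1-yl)oxy]dimethylsilane; 3 tert-butyl 3-oxobutanoate
Product: 4 tert-butyl 2-acetyl-6-[(tert-butyldimethylsilyl)oxy]hex-4-ynoate (racemic)
Conditions: NaH, THF, 0 °C; then 2, NaI (cat.), THF/DMF, rt → 50 °C
Reagents that add atoms: none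
Why: Acetoacetic ester C-alkylation of the sodium enolate with a primary propargylic halide (iodide exchange speeds the SN2 step, a slight excess of 3 limits dialkylation); the new stereocenter is racemic and is removed in step 3.

Step 3
Reactants: 4 tert-butyl 2-acetyl-6-[(tert-butyldimethylsilyl)oxy]hex-4-ynoate
Product: 5 tert-butyl (2Z)-2-{4-[(tert-butyldimethylsilyl)oxy]but-2-yn-1-yl}-3-{[(trifluoromethyl)sulfonyl]oxy}but-2-enoate
Conditions: Tf2O, sat. aq. LiOH, toluene, 5 °C
Reagents that add atoms: trifluoromethanesulfonic anhydride, O=S(=O)(OS(=O)(=O)C(F)(F)F)C(F)(F)F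
Why: O-triflation of the chelated lithium enolate of the β-keto ester should give the enol triflate with the triflate cis to the ester, the geometry the later lactonisation needs.

Step 4
Reactants: 6 furan-3-carbaldehyde
Product: 7 3-ethynylfuran
Conditions: dimethyl (1-diazo-2-oxopropyl)phosphonate, K2CO3, MeOH, 0 °C → rt; used as a solution
Reagents that add atoms: dimethyl (1-diazo-2-oxopropyl)phosphonate, CC(=O)C(=[N+]=[N-])P(=O)(OC)OC
Why: Seyferth–Gilbert homologation with the Ohira–Bestmann reagent converts the aldehyde into the terminal alkyne under mild base that the furan tolerates.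

Step 5
Reactants: 5 the (Z)-enol triflate; 7 3-ethynylfuran
Product: 8 tert-butyl (2Z)-2-{4-[(tert-butyldimethylsilyl)oxy]but-2-yn-1-yl}-5-(furan-3-yl)-3-methylpent-2-en-4-ynoate
Conditions: PdCl2(PPh3)2 (cat.), CuI (cat.), Et3N, THF, rt
Reagents that add atoms: none
Why: Sonogashira coupling of the electron-poor enol triflate with the terminal alkyne proceeds with retention of alkene geometry, so the alkyne ends cis to the ester.

Step 6
Reactants: 8 the (Z)-enynoate
Product: 10 6-(furan-3-yl)-3-(4-hydroxybut-2-yn-1-yl)-4-methyl-2H-pyran-2-one, via silyl-protected pyrone 9 (not isolated)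
Conditions: Ph3PAuCl (cat.), AgOTf (cat.), CH2Cl2, rt; then MeOH, camphorsulfonic acid (cat.), rt
Reagents that add atoms: none
Why: Gold-catalysed 6-endo-dig lactonisation, in which the cis ester carbonyl oxygen attacks the activated alkyne at the furyl-bearing carbon (the one best able to carry positive charge), isobutene is lost and protodeauration gives the 2-pyranone; acidic methanol then cleaves the silyl ether.

Step 7
Reactants: 10 6-(furan-3-yl)-3-(4-hydroxybut-2-yn-1-yl)-4-methyl-2H-pyran-2-one
Product: 11 6-(furan-3-yl)-3-[(2Z)-4-hydroxy-3-(tributylstannyl)but-2-en-1-yl]-4-methyl-2H-pyran-2-one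
Conditions: Bu3SnH, [(C5Me5)RuCl]4 (cat.), CH2Cl2, rt
Reagents that add atoms: tributyltin hydride, CCCC[SnH](CCCC)CCCC
Why: Hydroxyl-directed ruthenium-catalysed trans-hydrostannation of a propargylic alcohol, in which hydrogen bonding of the free OH to the chloride ligand steers tin to the alkyne carbon next to the carbinol (C5) and hydrogen to C6.

Step 8
Reactants: 11 the alkenylstannane
Product: 12 6-(furan-3-yl)-3-[(2Z)-4-hydroxy-3-iodobut-2-en-1-yl]-4-methyl-2H-pyran-2-one
Conditions: I2 (1.0 equiv), CH2Cl2, 0 °C
Reagents that add atoms: iodine, II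
Why: Iododestannylation of an alkenylstannane is fast at 0 °C and occurs with retention, and a single equivalent of iodine should spare the furan.

Step 9
Reactants: 12 the alkenyl iodide; 13 tributyl(1-ethoxyethenyl)stannane
Product: 15 6-(furan-3-yl)-3-[(2Z)-3-(hydroxymethyl)-4-oxopent-2-en-1-yl]-4-methyl-2H-pyran-2-one, via ethoxydiene 14 (not isolated)
Conditions: Pd(PPh3)4 (cat.), CuI (cat.), DMF, 50 °C; then 1 M HCl, THF, 0 °C
Reagents that add atoms: water, O
Why: Stille coupling with the 1-ethoxyvinyl stannane as an acetyl anion equivalent, followed by mild hydrolysis of the enol ether, installs the methyl ketone (C10, C1) while tolerating the free allylic alcohol.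

Step 10
Reactants: 15 the hydroxymethyl enone
Product: 16 3-[(2E)-3-(bromomethyl)-4-oxopent-2-en-1-yl]-6-(furan-3-yl)-4-methyl-2H-pyran-2-one
Conditions: CBr4, PPh3, CH2Cl2, 0 °C
Reagents that add atoms: carbon tetrabromide, BrC(Br)(Br)Br
Why: The Appel reaction converts the primary allylic alcohol into the bromide under neutral conditions that leave enone, pyrone and furan untouched.

Step 11
Reactants: 17 (1,3-dioxolan-2-ylmethyl)magnesium bromide; 18 diethyl oxalate (excess)
Product: 19 ethyl 3-(1,3-dioxolan-2-yl)-2-oxopropanoate
Conditions: THF, −78 °C, Grignard added to the oxalate; aq. NH4Cl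
Reagents that add atoms: none
Why: Grignard addition to excess dialkyl oxalate at low temperature stops at the α-keto ester, because the tetrahedral magnesium alkoxide survives until work-up.

Step 12
Reactants: 19 ethyl 3-(1,3-dioxolan-2-yl)-2-oxopropanoate
Product: 20 potassium 3-(1,3-dioxolan-2-yl)-2-oxopropanoate
Conditions: KOH (1.0 equiv), EtOH/H2O, 0 °C; concentrate and dry in vacuo
Reagents that add atoms: potassium hydroxide, [K+].[OH-]
Why: Saponification of an α-keto ester is very fast with one equivalent of hydroxide at 0 °C, which should leave the acetal intact and give the dry carboxylate salt.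

Step 13
Reactants: 16 the allylic bromide; 20 the potassium carboxylate
Product: 21 (2Z)-2-acetyl-4-[6-(furan-3-yl)-4-methyl-2-oxo-2H-pyran-3-yl]but-2-en-1-yl 3-(1,3-dioxolan-2-yl)-2-oxopropanoate
Conditions: DMF, 0 °C → rt
Reagents that add atoms: none
Why: SN2 displacement of the activated primary allylic bromide by the carboxylate in a dipolar aprotic solvent forms the ester at the CH2 carbon and keeps the conjugated trisubstituted enone.

Step 14
Reactants: 21 the enone α-keto ester
Product: 23 (3R,4R)-4-acetyl-3-(1,3-dioxolan-2-ylmethyl)-4-{2-[6-(furan-3-yl)-4-methyl-2-oxo-2H-pyran-3-yl]ethyl}-3-hydroxyoxolan-2-one, via copper enolate 22 (not isolated)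
Conditions: Cu(OAc)2·H2O (5 mol %), DTBM-SEGPHOS (5.5 mol %, the antipode that furnishes the (4R,5R) series), (EtO)2MeSiH (1.5 equiv), toluene, −40 → −20 °C; then aq. NH4Cl
Reagents that add atoms: none
Why: Proposed new method: the bisphosphine-bound copper hydride generated from Cu(OAc)2 and the silane should add hydride to C6 of the enone and leave a copper enolate at C5 (22), which adds through a copper-bridged six-membered transition state to the C4 carbonyl of the tethered keto ester, after which the silane silylates the copper aldolate (blocking retro-aldol) and regenerates the hydride. The closest known reaction type is the copper-hydride reductive aldol cyclisation of enones and enoates onto tethered ketones, which has not been shown for an α-(acyloxymethyl) enone with an α-keto ester acceptor and a fully substituted enolate. The lactone closes in the 5-(enolexo)-exo-trig mode. C4 and C5 are set together: the copper bridge between the enolate oxygen and the C4 oxygen places the hydroxyl cis to the acetyl group and trans to the C6 chain, and the chiral bisphosphine selects the enolate face and hence the (4R,5R) series. The step needs conjugate reduction of the enone ahead of 1,2-reduction of the keto ester and ahead of attack on the pyrone, and aldol addition ahead of expulsion of the C19 carboxylate from the enolate. The soft hindered hydride, the pyrone being fully substituted at its β and δ carbons, the five-atom tether to the most electrophilic carbonyl, and a covalent O–Cu enolate in cold non-polar solvent are relied on for this.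

Step 15
Reactants: 23 the acetyl hydroxy lactone
Product: 25 (3aR,7aR)-3a-{2-[6-(furan-3-yl)-4-methyl-2-oxo-2H-pyran-3-yl]ethyl}-6-[2-(trimethylsilyloxy)ethoxy]-7a-(trimethylsilyloxy)hexahydro-2-benzofuran-1,4-dione (both C6 epimers), via bis-silylated enol ether 24 (not isolated)
Conditions: TMSOTf (3.5 equiv), iPr2NEt (4 equiv), CH2Cl2, −78 → 0 °C
Reagents that add atoms: trimethylsilyl trifluoromethanesulfonate, C[Si](C)(C)OS(=O)(=O)C(F)(F)F
Why: One-pot enol silane formation and Mukaiyama-type addition to an acetal, in which the methyl ketone is silylated at its only enolisable position (C1), the carbinol is capped, and the enol silane attacks the oxocarbenium ion opened from the dioxolane in a 6-(enolendo)-exo-trig closure whose trans ring fusion is dictated by C4 and C5 (the new C2 centre is removed in step 16).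

Step 16
Reactants: 25 the bicyclic β-alkoxy ketone
Product: 27 (3aR,7aR)-3a-{2-[6-(furan-3-yl)-4-methyl-2-oxo-2H-pyran-3-yl]ethyl}-7a-hydroxy-3a,7a-dihydro-2-benzofuran-1,4(3H,7H)-dione, via desilylated alkoxy ketone 26 (not isolated)
Conditions: TsOH·H2O (0.3 equiv), toluene, rt → 50 °C
Reagents that add atoms: none
Why: Acid-catalysed β-elimination of the C2 alkoxy group through the ketone enol should give the conjugated enone while the acid cleaves both trimethylsilyl ethers, and the tertiary carbinol should persist because ionisation at C4 is disfavoured next to the lactone carbonyl.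

**Compound list**

1 | 4-chlorobut-2-yn-1-ol | OCC#CCCl | starting material
2 | tert-butyl[(4-chlorobut-2-yn-1-yl)oxy]dimethylsilane | CC(C)(C)[Si](C)(C)OCC#CCCl | intermediate
3 | tert-butyl 3-oxobutanoate (tert-butyl acetoacetate) | CC(=O)CC(=O)OC(C)(C)C | starting material
4 | tert-butyl 2-acetyl-6-[(tert-butyldimethylsilyl)oxy]hex-4-ynoate (racemic) | CC(=O)C(CC#CCO[Si](C)(C)C(C)(C)C)C(=O)OC(C)(C)C | intermediate
5 | tert-butyl (2Z)-2-{4-[(tert-butyldimethylsilyl)oxy]but-2-yn-1-yl}-3-{[(trifluoromethyl)sulfonyl]oxy}but-2-enoate | C/C(OS(=O)(=O)C(F)(F)F)=C(\CC#CCO[Si](C)(C)C(C)(C)C)C(=O)OC(C)(C)C | intermediate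
6 | furan-3-carbaldehyde | O=Cc1ccoc1 | starting material
7 | 3-ethynylfuran | C#Cc1ccoc1 | intermediate
8 | tert-butyl (2Z)-2-{4-[(tert-butyldimethylsilyl)oxy]but-2-yn-1-yl}-5-(furan-3-yl)-3-methylpent-2-en-4-ynoate | C/C(C#Cc1ccoc1)=C(\CC#CCO[Si](C)(C)C(C)(C)C)C(=O)OC(C)(C)C | intermediate
9 | 3-{4-[(tert-butyldimethylsilyl)oxy]but-2-yn-1-yl}-6-(furan-3-yl)-4-methyl-2H-pyran-2-one | Cc1cc(-c2ccoc2)oc(=O)c1CC#CCO[Si](C)(C)C(C)(C)C | intermediate (not isolated)
10 | 6-(furan-3-yl)-3-(4-hydroxybut-2-yn-1-yl)-4-methyl-2H-pyran-2-one | Cc1cc(-c2ccoc2)oc(=O)c1CC#CCO | intermediate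
11 | 6-(furan-3-yl)-3-[(2Z)-4-hydroxy-3-(tributylstannyl)but-2-en-1-yl]-4-methyl-2H-pyran-2-one | Cc1cc(-c2ccoc2)oc(=O)c1C/C=C(/CO)[Sn](CCCC)(CCCC)CCCC | intermediate
12 | 6-(furan-3-yl)-3-[(2Z)-4-hydroxy-3-iodobut-2-en-1-yl]-4-methyl-2H-pyran-2-one | Cc1cc(-c2ccoc2)oc(=O)c1C/C=C(/CO)I | intermediate
13 | tributyl(1-ethoxyethenyl)stannane | CCOC(=C)[Sn](CCCC)(CCCC)CCCC | starting material
14 | 3-[(2Z)-4-ethoxy-3-(hydroxymethyl)penta-2,4-dien-1-yl]-6-(furan-3-yl)-4-methyl-2H-pyran-2-one | Cc1cc(-c2ccoc2)oc(=O)c1C/C=C(/CO)C(=C)OCC | intermediate (not isolated)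
15 | 6-(furan-3-yl)-3-[(2Z)-3-(hydroxymethyl)-4-oxopent-2-en-1-yl]-4-methyl-2H-pyran-2-one | Cc1cc(-c2ccoc2)oc(=O)c1C/C=C(/CO)C(C)=O | intermediate
16 | 3-[(2E)-3-(bromomethyl)-4-oxopent-2-en-1-yl]-6-(furan-3-yl)-4-methyl-2H-pyran-2-one | Cc1cc(-c2ccoc2)oc(=O)c1C/C=C(/CBr)C(C)=O | intermediate
17 | (1,3-dioxolan-2-ylmethyl)magnesium bromide (THF solution) | Br[Mg]CC1OCCO1 | starting material
18 | diethyl oxalate | CCOC(=O)C(=O)OCC | starting material
19 | ethyl 3-(1,3-dioxolan-2-yl)-2-oxopropanoate | CCOC(=O)C(=O)CC1OCCO1 | intermediate
20 | potassium 3-(1,3-dioxolan-2-yl)-2-oxopropanoate | [K+].[O-]C(=O)C(=O)CC1OCCO1 | intermediate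
21 | (2Z)-2-acetyl-4-[6-(furan-3-yl)-4-methyl-2-oxo-2H-pyran-3-yl]but-2-en-1-yl 3-(1,3-dioxolan-2-yl)-2-oxopropanoate (key-step precursor) | Cc1cc(-c2ccoc2)oc(=O)c1C/C=C(/COC(=O)C(=O)CC3OCCO3)C(C)=O | intermediate
22 | copper enolate of 21 after hydride addition to C6 (O–Cu at C10, C10=C5 double bond; bisphosphine on copper not drawn) | CC(O[Cu])=C(CCc1c(C)cc(-c2ccoc2)oc1=O)COC(=O)C(=O)CC3OCCO3 | intermediate (not isolated)
23 | (3R,4R)-4-acetyl-3-(1,3-dioxolan-2-ylmethyl)-4-{2-[6-(furan-3-yl)-4-methyl-2-oxo-2H-pyran-3-yl]ethyl}-3-hydroxyoxolan-2-one (key-step product) | CC(=O)[C@]1(CCc2c(C)cc(-c3ccoc3)oc2=O)COC(=O)[C@@]1(O)CC4OCCO4 | intermediate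
24 | 23 as its tertiary trimethylsilyl ether and trimethylsilyl enol ether of the methyl ketone (configuration unchanged) | C=C(O[Si](C)(C)C)[C@]1(CCc2c(C)cc(-c3ccoc3)oc2=O)COC(=O)[C@@]1(O[Si](C)(C)C)CC4OCCO4 | intermediate (not isolated)
25 | (3aR,7aR)-3a-{2-[6-(furan-3-yl)-4-methyl-2-oxo-2H-pyran-3-yl]ethyl}-6-[2-(trimethylsilyloxy)ethoxy]-7a-(trimethylsilyloxy)hexahydro-2-benzofuran-1,4-dione (both C6 epimers) | Cc1cc(-c2ccoc2)oc(=O)c1CC[C@@]12COC(=O)[C@@]1(O[Si](C)(C)C)CC(OCCO[Si](C)(C)C)CC2=O | intermediate
26 | (3aR,7aR)-3a-{2-[6-(furan-3-yl)-4-methyl-2-oxo-2H-pyran-3-yl]ethyl}-7a-hydroxy-6-(2-hydroxyethoxy)hexahydro-2-benzofuran-1,4-dione | Cc1cc(-c2ccoc2)oc(=O)c1CC[C@@]12COC(=O)[C@@]1(O)CC(OCCO)CC2=O | intermediate (not isolated)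
27 | (3aR,7aR)-3a-{2-[6-(furan-3-yl)-4-methyl-2-oxo-2H-pyran-3-yl]ethyl}-7a-hydroxy-3a,7a-dihydro-2-benzofuran-1,4(3H,7H)-dione | Cc1cc(-c2ccoc2)oc(=O)c1CC[C@@]12COC(=O)[C@@]1(O)CC=CC2=O | target

**Step count**

Total: 16 steps. Longest linear sequence: 13 steps (1, 2, 3, 5, 6, 7, 8, 9, 10, 13, 14, 15, 16).

**Steps most likely to fail**

Step 14 (the labelled step). The copper enolate may expel the C19 carboxylate before it finds the C4 carbonyl (net allylic reduction), hydride may reach the keto ester carbonyl before the enone, or facial selection by the ligand may be weak. The fallback sets out from 21 and separates enolate formation from bond formation. Conjugate hydrosilylation of the enone with Et3SiH and RhCl(PPh3)3 (a monohydrosilane adds 1,4 to enones far faster than it reduces ketones) should give the triethylsilyl enol ether F1, a neutral species that cannot lose the carboxylate. Cu(OTf)2 with C2-symmetric 2,2'-(propane-2,2-diyl)bis(4-tert-butyl-4,5-dihydrooxazole), used as the enantiomer that leads to 23, then binds the keto ester as a five-membered chelate and promotes an intramolecular Mukaiyama aldol with silyl transfer, giving the triethylsilyl ether of the aldol lactone F2. The relative configuration then comes from an open transition state and has to be confirmed, and the ligand antipode is chosen accordingly. HF·pyridine in THF returns the route to 23.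

Step 15. The ring-opened dioxolane may re-close, or the enol silane may be protodesilylated, faster than carbon–carbon bond formation to the strained trans-fused ring. The fallback sets out from 23 and changes the closure to a protic aldol condensation. Brief hydrolysis of the acetal (1 M HCl, THF, rt) should give the keto aldehyde F3, and TsOH in toluene at 40 °C then closes C1–C2 through the ketone enol and dehydrates the aldol, rejoining the route at 27.

Step 16. Ionisation of an equatorial alkoxy group may be slow, so that acid-mediated degradation of the furan, or dehydration or retro-aldol cleavage at the C4 carbinol, overtakes the elimination. The fallback sets out from 25 and keeps the tertiary oxygen silylated, which blocks retro-aldol cleavage. DBU in CH2Cl2 at 0 °C effects an E1cB elimination of the alkoxy group to the silyl-protected enone F4, run cold and stopped early to limit vinylogous loss of the silyloxy group. HF·pyridine in THF at 0 °C then removes the silyl ether and rejoins the route at 27.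

**Further compounds**

F1 | step 14 | triethylsilyl enol ether of the C10 ketone of 21 with C6 reduced | CC(O[Si](CC)(CC)CC)=C(CCc1c(C)cc(-c2ccoc2)oc1=O)COC(=O)C(=O)CC3OCCO3
F2 | step 14 | triethylsilyl ether of 23 at the tertiary carbinol | CC(=O)[C@]1(CCc2c(C)cc(-c3ccoc3)oc2=O)COC(=O)[C@@]1(O[Si](CC)(CC)CC)CC4OCCO4
F3 | step 15 | 2-[(3R,4R)-4-acetyl-4-{2-[6-(furan-3-yl)-4-methyl-2-oxo-2H-pyran-3-yl]ethyl}-3-hydroxy-2-oxooxolan-3-yl]acetaldehyde | CC(=O)[C@]1(CCc2c(C)cc(-c3ccoc3)oc2=O)COC(=O)[C@@]1(O)CC=O
F4 | step 16 | trimethylsilyl ether of 27 at the tertiary carbinol | Cc1cc(-c2ccoc2)oc(=O)c1CC[C@@]12COC(=O)[C@@]1(O[Si](C)(C)C)CC=CC2=O
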